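**Plan** (labdane numbering: ring A = C1–C5, C10; ring B = C5–C10; C17 on C8, C18/C19 on C4, C20 on C10, C11–C16 side chain)
1. Retrosynthesis: cut C12–C13 (B-alkyl Suzuki coupling with bromobutenolide 21) and C11=C12 (Wittig); take C3, C4 (C18 methyl) and C8 back to a C3/C19/C17 tricarbonyl; then cut C5–C10 and C8–C9 together.
2. Enabling feature: in ring B the C5–C10 and C8–C9 bonds lie across the ring from each other, so with a C6=C7 bond ring B is the cyclohexene of a Diels–Alder reaction between a C5=C6–C7=C8 diene and a C9=C10 dienophile (C11 as CHO). The C1–C4 chain of ring A is the tether, so one intramolecular cycloaddition closes rings A and B and sets C5, C8, C9 and C10.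
3. Forward: geraniol gives C1–C3, C9–C11, C20 and the E C9=C10 bond; an iridium-catalysed (hydroxymethyl)allylation adds C4–C6 and C19; an oxidative Heck reaction adds C7, C8 and C17; the cycloaddition forms ring A and ring B together; the butenolide is coupled last.
4. Stereochemistry: the two allylation stereocentres (C3, C4) are temporary. Locked in a phenyl-equatorial 1,3-dioxane (temporary ring) they fix the diene face; alkene geometries and the endo transition state give C5, C9 and C10.
5. The helpers then leave: C8 is set by epimerising the C17 aldehyde, C4 by C-methylation of the 3-oxo-4-formyl enolate anti to C20, C3 by axial hydride delivery.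

Key step: step 9

Assumption: the (R)-bisphosphine in step 3 is taken to give the 2S,3S diol 6 by analogy with related iridium allylations; if the sense proves opposite, the antipodal ligand is used.

**Step 1**
Reactants: 1 geraniol
Product: 2 tert-butyl{[(2E)-3,7-dimethylocta-2,6-dien-1-yl]oxy}diphenylsilane
Conditions: TBDPSCl, imidazole, DMF, 0 °C → rt
Reagents that add atoms: tert-butyl(chloro)diphenylsilane, CC(C)(C)[Si](Cl)(c1ccccc1)c1ccccc1
Why: Imidazole-promoted silylation of the primary allylic alcohol gives a silyl ether that tolerates the peracid, acid, iridium and palladium steps ahead and is removed by fluoride in step 7; no stereocentre is formed.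

**Step 2**
Reactants: 2 tert-butyl{[(2E)-3,7-dimethylocta-2,6-dien-1-yl]oxy}diphenylsilane
Product: 4 (4E)-6-[(tert-butyldiphenylsilyl)oxy]-4-methylhex-4-enal, via 6,7-epoxide 3 (not isolated)
Conditions: mCPBA, CH2Cl2, −20 → 0 °C; then H5IO6, THF–H2O, 0 °C
Reagents that add atoms: 3-chloroperbenzoic acid, OOC(=O)c1cccc(Cl)c1
Why: Electrophilic epoxidation prefers the remote, more electron-rich 6,7-alkene (the 2,3-alkene is deactivated by the allylic oxygen) and periodic acid then hydrolyses and cleaves the epoxide (glycol cleavage), so the E alkene that becomes C9=C10 is kept.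

**Step 3**
Reactants: 4 (4E)-6-[(tert-butyldiphenylsilyl)oxy]-4-methylhex-4-enal; 5 4-ethenyl-1,3-dioxolan-2-one (racemic)
Product: 6 (2S,3S,6E)-8-[(tert-butyldiphenylsilyl)oxy]-2-ethenyl-6-methyloct-6-ene-1,3-diol
Conditions: [Ir(cod)Cl]2 (cat.), (R)-SEGPHOS, 4-cyano-3-nitrobenzoic acid (cat.), K3PO4 (cat.), 2-propanol (2 equiv), THF, 70 °C
Reagents that add atoms: none
Why: Iridium-catalysed transfer-hydrogenative carbonyl (hydroxymethyl)allylation: decarboxylative ionisation of 5 gives a π-allyliridium whose E σ-allyl form adds to the aldehyde through a closed chair transition state (anti 1,3-diol) while the chiral bisphosphine fixes the carbinol as S.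

**Step 4**
Reactants: 6 (2S,3S,6E)-8-[(tert-butyldiphenylsilyl)oxy]-2-ethenyl-6-methyloct-6-ene-1,3-diol
Product: 7 tert-butyl({(2E)-5-[(2R,4S,5S)-5-ethenyl-2-phenyl-1,3-dioxan-4-yl]-3-methylpent-2-en-1-yl}oxy)diphenylsilane
Conditions: PhCH(OMe)2, camphorsulfonic acid (cat.), CH2Cl2, rt
Reagents that add atoms: benzaldehyde dimethyl acetal, COC(OC)c1ccccc1
Why: Acid-catalysed transacetalisation under thermodynamic control gives the 1,3-dioxane with phenyl and the side chain equatorial, which forces the vinyl group axial; this temporary ring is the conformational lock for step 9.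

**Step 5**
Reactants: 8 benzyl prop-2-yn-1-yl ether
Product: 9 2-[(1E)-3-(benzyloxy)prop-1-en-1-yl]-4,4,5,5-tetramethyl-1,3,2-dioxaborolane
Conditions: pinacolborane, Cp2Zr(H)Cl (cat.), Et3N (cat.), neat, 60 °C
Reagents that add atoms: pinacolborane, CC1(C)OBOC1(C)C
Why: Zirconium-catalysed syn-hydroboration of the terminal alkyne puts boron on the terminal carbon and gives only the E alkenylboronate.

**Step 6**
Reactants: 7 tert-butyl({(2E)-5-[(2R,4S,5S)-5-ethenyl-2-phenyl-1,3-dioxan-4-yl]-3-methylpent-2-en-1-yl}oxy)diphenylsilane; 9 2-[(1E)-3-(benzyloxy)prop-1-en-1-yl]-4,4,5,5-tetramethyl-1,3,2-dioxaborolane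
Product: 10 tert-butyl({(2E)-5-[(2R,4S,5S)-5-[(1E,3E)-5-(benzyloxy)penta-1,3-dien-1-yl]-2-phenyl-1,3-dioxan-4-yl]-3-methylpent-2-en-1-yl}oxy)diphenylsilane
Conditions: Pd(OAc)2 (cat.), 1,2-bis(phenylsulfinyl)ethane (cat.), 2,6-dimethyl-1,4-benzoquinone, AcOH, 1,4-dioxane, 45 °C
Reagents that add atoms: none
Why: Oxidative Heck vinylation (transmetalation of 9 to divalent palladium, insertion of the monosubstituted alkene, β-hydride elimination toward the new vinyl group, reoxidation by the quinone) should give the conjugated E,E diene; the trisubstituted alkene does not insert and the dioxane stereocentres are not touched.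

**Step 7**
Reactants: 10 silyl ether of the dienyl dioxane
Product: 11 (2E)-5-[(2R,4S,5S)-5-[(1E,3E)-5-(benzyloxy)penta-1,3-dien-1-yl]-2-phenyl-1,3-dioxan-4-yl]-3-methylpent-2-en-1-ol
Conditions: TBAF, THF, 0 °C → rt
Reagents that add atoms: none
Why: Fluoride-induced desilylation frees the allylic alcohol; acetal, benzyl ether and diene are inert.

**Step 8**
Reactants: 11 (2E)-5-[(2R,4S,5S)-5-[(1E,3E)-5-(benzyloxy)penta-1,3-dien-1-yl]-2-phenyl-1,3-dioxan-4-yl]-3-methylpent-2-en-1-ol
Product: 12 (2E)-5-[(2R,4S,5S)-5-[(1E,3E)-5-(benzyloxy)penta-1,3-dien-1-yl]-2-phenyl-1,3-dioxan-4-yl]-3-methylpent-2-enal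
Conditions: MnO2, CH2Cl2, rt
Reagents that add atoms: none
Why: MnO2 oxidises only the allylic alcohol (allylic oxidation) and gives the E enal, the dienophile, without isomerisation under neutral conditions.

**Step 9**
Reactants: 12 (2E)-5-[(2R,4S,5S)-5-[(1E,3E)-5-(benzyloxy)penta-1,3-dien-1-yl]-2-phenyl-1,3-dioxan-4-yl]-3-methylpent-2-enal
Product: 13 cycloadduct aldehyde: trans-fused Δ6-octalin with C20 methyl, C11 formyl and C17 benzyloxymethyl on one face and H5 on the other; 2-phenyl-1,3-dioxane cis-fused at C3–C4 (C3–O axial; C19 equatorial)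
Conditions: Me2AlCl (1.2 equiv), CH2Cl2, −78 → −20 °C; aqueous HCl quench
Reagents that add atoms: none
Why: The Me2AlCl-complexed E enal (C9=C10) and the 5E,7E diene combine in a concerted, asynchronous, normal-electron-demand [4+2] cycloaddition. The closest known reaction type is the Lewis-acid-promoted type 1 intramolecular Diels–Alder reaction of 2,7,9-decatrienals with a four-carbon tether, which gives trans-fused octalins. Ring B closes as the cyclohexene of the cycloaddition (C5–C10 and C8–C9) and ring A as a six-membered ring through the C1–C4 tether held in a chair. C9 and C10 (C11 cis to C20) follow from the E dienophile, C8 (C17 cis to C11) from the E C7=C8 bond, and the trans C5/C10 fusion from the endo transition state with the formyl group under the diene. The absolute sense comes from the dioxane: with phenyl and the tether chain equatorial the dienyl group is axial, only one ring A chair (C3–O axial, C19 equatorial) joins the two, and the dienophile therefore reaches a single diene face. The step needs endo over exo selectivity, secured by the Lewis acid, and this facial selectivity, secured by the chair-locked temporary ring (the other face would need a boat ring A or the dioxane chair with phenyl and chain axial).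

**Step 10**
Reactants: 13 cycloadduct aldehyde
Product: 15 lactol diol (C17–O–C11 hemiacetal ring cis-fused on C8–C9; free 3-OH and 19-OH; anomer mixture), via hydroxy aldehyde 14 (not isolated)
Conditions: H2 (1 atm), Pd(OH)2/C, EtOAc–THF, rt
Reagents that add atoms: none
Why: Heterogeneous hydrogenation saturates the C6=C7 bond and hydrogenolysis removes the benzyl ether and the benzylidene ring in the same operation; the freed C17 hydroxyl, cis to the formyl group, closes to the five-membered lactol, which masks the aldehyde and protects C9.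

**Step 11**
Reactants: 15 lactol diol
Product: 16 vinyl triol (C9 vinyl equatorial; 3-OH axial; C19 hydroxymethyl equatorial on C4; C17 hydroxymethyl axial on C8)
Conditions: Ph3PCH3Br, KOtBu, THF, 0 → 45 °C
Reagents that add atoms: methyltriphenylphosphonium bromide, C[P+](c1ccccc1)(c1ccccc1)c1ccccc1.[Br-]
Why: Wittig methylenation of the lactol through its open hydroxy aldehyde form (excess ylide deprotonates the hydroxyls) gives the C9 vinyl group with C9 unchanged.

**Step 12**
Reactants: 16 vinyl triol
Product: 18 3-oxo-4-formyl-8-formyl vinyl decalin with the C17 formyl group equatorial (ring A present as the enolised hydroxymethylene ketone), via axial-formyl tricarbonyl 17 (not isolated)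
Conditions: Dess–Martin periodinane, pyridine, CH2Cl2, 0 °C → rt; then DBU, rt
Reagents that add atoms: none
Why: Dess–Martin oxidation converts all three carbinols to carbonyls, which erases the temporary C3 and C4 centres, and DBU then equilibrates the C17 aldehyde from the axial position (1,3-diaxial to C20) to the equatorial one, which sets C8 under thermodynamic control.

**Step 13**
Reactants: 18 3-oxo-4-formyl-8-formyl vinyl decalin
Product: 19 4-methyl-3-oxo-4,8-diformyl vinyl decalin (C18 methyl equatorial; C19 formyl axial and cis to C20)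
Conditions: MeI, K2CO3, acetone, rt
Reagents that add atoms: iodomethane, CI
Why: C-Alkylation of the 1,3-dicarbonyl enolate with iodomethane occurs on the face of ring A opposite the axial C20 methyl, so the new methyl (C18) is equatorial and the formyl group (C19) axial, which sets the C4 quaternary centre.

**Step 14**
Reactants: 19 4-methyl-3-oxo-4,8-diformyl vinyl decalin
Product: 20 vinyl triol with the target configuration at C3, C4, C5, C8, C9 and C10 (the target lacking C13–C16)
Conditions: NaBH4, MeOH–THF, −20 → 0 °C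
Reagents that add atoms: none
Why: NaBH4 reduces both aldehydes and the ketone; hydride adds axially to the 4,4-disubstituted C3 ketone, on the face away from the axial C19 and C20 groups, and gives the equatorial 3-hydroxyl of the target.

**Step 15**
Reactants: 20 vinyl triol; 21 3-bromofuran-2(5H)-one
Product: 23 14-deoxy-17-hydroxyandrographolide, via B-alkyl borane 22 (not isolated)
Conditions: 9-BBN (excess), THF, 0 °C → rt; then 21, PdCl2(dppf) (cat.), AsPh3, Cs2CO3, DMF–H2O, rt
Reagents that add atoms: none
Why: 9-BBN hydroborates the vinyl group at the terminal carbon (the hydroxyls are held as borinates) and the B-alkyl Suzuki–Miyaura coupling with the α-bromobutenolide forms the C12–C13 bond under mild base without touching any stereocentre.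

**Compound list**
1 | geraniol | CC(C)=CCC/C(C)=C/CO | starting material
2 | tert-butyl{[(2E)-3,7-dimethylocta-2,6-dien-1-yl]oxy}diphenylsilane | CC(C)=CCC/C(C)=C/CO[Si](c1ccccc1)(c1ccccc1)C(C)(C)C | intermediate
3 | 6,7-epoxide of 2 (racemic, not isolated) | CC1(C)OC1CC/C(C)=C/CO[Si](c1ccccc1)(c1ccccc1)C(C)(C)C | intermediate
4 | (4E)-6-[(tert-butyldiphenylsilyl)oxy]-4-methylhex-4-enal | O=CCC/C(C)=C/CO[Si](c1ccccc1)(c1ccccc1)C(C)(C)C | intermediate
5 | 4-ethenyl-1,3-dioxolan-2-one (racemic) | C=CC1COC(=O)O1 | starting material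
6 | (2S,3S,6E)-8-[(tert-butyldiphenylsilyl)oxy]-2-ethenyl-6-methyloct-6-ene-1,3-diol | OC[C@H](C=C)[C@@H](O)CC/C(C)=C/CO[Si](c1ccccc1)(c1ccccc1)C(C)(C)C | intermediate
7 | tert-butyl({(2E)-5-[(2R,4S,5S)-5-ethenyl-2-phenyl-1,3-dioxan-4-yl]-3-methylpent-2-en-1-yl}oxy)diphenylsilane | C=C[C@H]1CO[C@@H](c2ccccc2)O[C@H]1CC/C(C)=C/CO[Si](c2ccccc2)(c2ccccc2)C(C)(C)C | intermediate
8 | benzyl prop-2-yn-1-yl ether | C#CCOCc1ccccc1 | starting material
9 | 2-[(1E)-3-(benzyloxy)prop-1-en-1-yl]-4,4,5,5-tetramethyl-1,3,2-dioxaborolane | CC1(C)OB(/C=C/COCc2ccccc2)OC1(C)C | intermediate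
10 | silyl ether of the (2R,4S,5S)-5-[(1E,3E)-5-(benzyloxy)penta-1,3-dienyl]-2-phenyl-1,3-dioxane | c1ccccc1COC/C=C/C=C/[C@H]2CO[C@@H](c3ccccc3)O[C@H]2CC/C(C)=C/CO[Si](c3ccccc3)(c3ccccc3)C(C)(C)C | intermediate
11 | (2E)-5-[(2R,4S,5S)-5-[(1E,3E)-5-(benzyloxy)penta-1,3-dien-1-yl]-2-phenyl-1,3-dioxan-4-yl]-3-methylpent-2-en-1-ol | c1ccccc1COC/C=C/C=C/[C@H]2CO[C@@H](c3ccccc3)O[C@H]2CC/C(C)=C/CO | intermediate
12 | (2E)-5-[(2R,4S,5S)-5-[(1E,3E)-5-(benzyloxy)penta-1,3-dien-1-yl]-2-phenyl-1,3-dioxan-4-yl]-3-methylpent-2-enal | c1ccccc1COC/C=C/C=C/[C@H]2CO[C@@H](c3ccccc3)O[C@H]2CC/C(C)=C/C=O | intermediate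
13 | cycloadduct aldehyde (trans-fused Δ6-octalin; C20, C11 formyl and C17 benzyloxymethyl cis; 3,19-O-benzylidene ring cis-fused) | c1ccccc1[C@@H]2OC[C@@H]3[C@H]4C=C[C@@H](COCc5ccccc5)[C@@H](C=O)[C@]4(C)CC[C@@H]3O2 | intermediate
14 | hydroxy aldehyde (saturated; free 3-OH, 19-OH and 17-OH; C11 formyl; not isolated) | OC[C@@H]1[C@H]2CC[C@@H](CO)[C@@H](C=O)[C@]2(C)CC[C@@H]1O | intermediate
15 | lactol diol (C17–O–C11 hemiacetal; anomer mixture) | OC[C@@H]1[C@H]2CC[C@H]3COC(O)[C@H]3[C@]2(C)CC[C@@H]1O | intermediate
16 | vinyl triol (3-OH axial; C19 equatorial; C17 axial) | OC[C@@H]1[C@H]2CC[C@@H](CO)[C@@H](C=C)[C@]2(C)CC[C@@H]1O | intermediate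
17 | tricarbonyl with axial C17 formyl (keto form shown; C4 enolised; not isolated) | O=CC1[C@H]2CC[C@@H](C=O)[C@@H](C=C)[C@]2(C)CCC1=O | intermediate
18 | tricarbonyl with equatorial C17 formyl (keto form shown; C4 enolised) | O=CC1[C@H]2CC[C@H](C=O)[C@@H](C=C)[C@]2(C)CCC1=O | intermediate
19 | 4-methyl-3-oxo-4,8-diformyl vinyl decalin (C18 equatorial; C19 formyl axial) | C[C@]1(C=O)[C@H]2CC[C@H](C=O)[C@@H](C=C)[C@]2(C)CCC1=O | intermediate
20 | vinyl triol with target configuration | C[C@]1(CO)[C@H]2CC[C@H](CO)[C@@H](C=C)[C@]2(C)CC[C@H]1O | intermediate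
21 | 3-bromofuran-2(5H)-one | O=C1OCC=C1Br | starting material
22 | B-alkyl-9-BBN borane of 20 with the three hydroxyls as 9-BBN borinates (not isolated) | C[C@]1(COB3C4CCCC3CCC4)[C@H]2CC[C@H](COB3C4CCCC3CCC4)[C@@H](CCB3C4CCCC3CCC4)[C@]2(C)CC[C@H]1OB3C4CCCC3CCC4 | intermediate
23 | 14-deoxy-17-hydroxyandrographolide | C[C@]1(CO)[C@H]2CC[C@H](CO)[C@@H](CCC3=CCOC3=O)[C@]2(C)CC[C@H]1O | target

**Count and risks**
Total step count: 15. Longest linear sequence: 14 (steps 1–4 and 6–15 from geraniol; step 5 is a one-step side branch).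

Most likely to fail, in this order:

The cycloaddition of step 9 may suffer from poor endo/exo (trans/cis ring fusion) selectivity with the β,β-disubstituted enal, or from Lewis-acid ionisation of the acetal or the dienyl ether. The fallback changes the activating group to a two-point-binding imide. It sets out from 12: Pinnick oxidation (NaClO2, NaH2PO4, 2-methyl-2-butene) should give the trienoic acid F1. Its mixed pivalic anhydride is acylated onto lithiated oxazolidin-2-one to give the N-acyl oxazolidinone F2. Chelation of Me2AlCl between the two carbonyls should enforce the s-cis endo cycloaddition and give the imide cycloadduct F3. LiBH4 reduction gives the primary alcohol F4, and Dess–Martin oxidation comes back to the route at 13.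

The oxidative Heck coupling of step 6 may stall on the hindered alkene, or lose the E,E geometry through palladium hydride migration or allylic oxidation. The fallback activates both partners instead. It sets out from 7: rhodium-catalysed dehydrogenative borylation of the terminal alkene (B2pin2, RhCl(CO)(PPh3)2 cat., toluene–MeCN, 80 °C) should give the E alkenylboronate F5. Compound 9 is converted by iododeboronation with retention (NaOH, I2, THF) into benzyl (2E)-3-iodoprop-2-en-1-yl ether F6. Suzuki–Miyaura coupling of F5 with F6 (Pd(PPh3)4, K3PO4, THF–H2O) comes back to the route at 10.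

The hydroboration–coupling of step 15 may fail through protodeboronation of the alkylborane or base-induced decomposition of the bromobutenolide. The fallback builds the butenolide by enolate alkylation. It sets out from 20: silylation (TESCl, imidazole) gives the tris(triethylsilyl) ether F7. Hydroboration–oxidation (9-BBN; NaBO3) gives the primary alcohol F8, and I2, PPh3, imidazole gives the iodide F9. Alkylation of the lithium enolate of 3-(phenylsulfanyl)oxolan-2-one (LDA, THF–HMPA) gives the α-phenylsulfanyl lactone F10. Oxidation to the sulfoxide (mCPBA, −78 °C), thermal syn-elimination (toluene, 110 °C) and desilylation (HF·pyridine) come back to the route at 23.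

**Further compounds**
F1 | step 9 | (2E)-5-[(2R,4S,5S)-5-[(1E,3E)-5-(benzyloxy)penta-1,3-dien-1-yl]-2-phenyl-1,3-dioxan-4-yl]-3-methylpent-2-enoic acid | c1ccccc1COC/C=C/C=C/[C@H]2CO[C@@H](c3ccccc3)O[C@H]2CC/C(C)=C/C(=O)O
F2 | step 9 | N-acyl oxazolidin-2-one of F1 | c1ccccc1COC/C=C/C=C/[C@H]2CO[C@@H](c3ccccc3)O[C@H]2CC/C(C)=C/C(=O)N4CCOC4=O
F3 | step 9 | imide cycloadduct (as 13 with C11 as N-acyl oxazolidinone) | c1ccccc1[C@@H]2OC[C@@H]3[C@H]4C=C[C@@H](COCc5ccccc5)[C@@H](C(=O)N6CCOC6=O)[C@]4(C)CC[C@@H]3O2
F4 | step 9 | C11 primary alcohol corresponding to 13 | c1ccccc1[C@@H]2OC[C@@H]3[C@H]4C=C[C@@H](COCc5ccccc5)[C@@H](CO)[C@]4(C)CC[C@@H]3O2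
F5 | step 6 | E alkenyl pinacolboronate derived from the vinyl group of 7 | CC1(C)OB(/C=C/[C@H]2CO[C@@H](c3ccccc3)O[C@H]2CC/C(C)=C/CO[Si](c3ccccc3)(c3ccccc3)C(C)(C)C)OC1(C)C
F6 | step 6 | benzyl (2E)-3-iodoprop-2-en-1-yl ether | I/C=C/COCc1ccccc1
F7 | step 15 | tris(triethylsilyl) ether of 20 | C[C@]1(CO[Si](CC)(CC)CC)[C@H]2CC[C@H](CO[Si](CC)(CC)CC)[C@@H](C=C)[C@]2(C)CC[C@H]1O[Si](CC)(CC)CC
F8 | step 15 | C12 primary alcohol of F7 | C[C@]1(CO[Si](CC)(CC)CC)[C@H]2CC[C@H](CO[Si](CC)(CC)CC)[C@@H](CCO)[C@]2(C)CC[C@H]1O[Si](CC)(CC)CC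
F9 | step 15 | C12 iodide of F7 | C[C@]1(CO[Si](CC)(CC)CC)[C@H]2CC[C@H](CO[Si](CC)(CC)CC)[C@@H](CCI)[C@]2(C)CC[C@H]1O[Si](CC)(CC)CC
F10 | step 15 | α-alkyl-α-phenylsulfanyl butyrolactone (epimer mixture at the lactone α-carbon) | C[C@]1(CO[Si](CC)(CC)CC)[C@H]2CC[C@H](CO[Si](CC)(CC)CC)[C@@H](CCC3(Sc4ccccc4)CCOC3=O)[C@]2(C)CC[C@H]1O[Si](CC)(CC)CC
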